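**Strategy.** The plan rests on cutting the C3–O3 bond of the catechol, which traces the target back to a salicylate (C1 carries the ester, C2 and C3 the hydroxyls). A di-tert-butylsilanol hung on O2 steers palladium into the benzene ring. Of the two carbons flanking C2, C1 is occupied by the ester, so C3–H is the sole reachable bond. In one operation the step installs O3 and ties O2 and O3 into a 1,3,2-benzodioxasilole ring, so the catechol emerges masked. The precursor is octadecyl salicylate bearing an O2–Si(t-Bu)2–OH group, with the C18 ester already in place. Fluoride then releases Gentiside E.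

Key step: step 3

Remark on the chemistry: the aryl C3–O bond made at palladium is not broken again, so O3 is taken to come from an acetate of PhI(OAc)2, the original silanol oxygen is taken to leave in acetic acid, and the ring-closing bond is therefore O3–Si.

Design note: the octadecyl ester is installed before the key step. A non-volatile alcohol cannot escape at 100 °C, so the silanol gains no driving force to cyclise onto the ester carbonyl, and only a buffered desilylation follows the risky step. Silylation and Si–OTf hydrolysis are run in one pot.

**Step 1**
Reactants: 1 methyl salicylate (1.5 equiv); 2 octadecan-1-ol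
Product: 3 octadecyl salicylate (octadecyl 2-hydroxybenzoate)
Conditions: Ti(OiPr)4 (5 mol %), neat, 140 °C, N2 sweep, MeOH distilled off; aqueous quench, filtration; surplus 1 removed in vacuo
Reagents that add atoms: none
Why: Ti(OiPr)4-catalysed transesterification is an equilibrium pulled towards 3 by removing methanol and by a surplus of volatile 1, which uses up the hard-to-separate fatty alcohol, while the neutral Lewis acid leaves the free phenol alone.

**Step 2**
Reactants: 3 octadecyl salicylate; 4 di-tert-butylsilyl bis(trifluoromethanesulfonate) (1.2 equiv)
Product: 6 octadecyl 2-[di-tert-butyl(hydroxy)silyloxy]benzoate, via silyl triflate 5 (not isolated)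
Conditions: 2,6-lutidine (3 equiv), CH2Cl2, 0 °C, slow addition of 3 to 4, then rt; then THF/H2O, 0 °C to rt
Reagents that add atoms: di-tert-butylsilyl bis(trifluoromethanesulfonate) 4, CC(C)(C)[Si](OS(=O)(=O)C(F)(F)F)(OS(=O)(=O)C(F)(F)F)C(C)(C)C; water, O
Why: This is phenol O-silylation with a silyl bis(triflate) followed by hydrolysis of the residual Si–OTf bond: the first triflate should be displaced even by the hydrogen-bonded phenol, whereas the two tert-butyl groups hinder entry of a second aryloxide and later keep silanol 6 from condensing to a disiloxane.

**Step 3**
Reactants: 6 octadecyl 2-[di-tert-butyl(hydroxy)silyloxy]benzoate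
Product: 9 octadecyl 2,2-di-tert-butyl-1,3,2-benzodioxasilole-4-carboxylate, via C3-acetoxy silanol 7 (not isolated), via silyl acetate 8 (not isolated)
Conditions: Pd(OPiv)2 (10 mol %), PhI(OAc)2 (2 equiv), toluene, 100 °C, sealed vessel
Reagents that add atoms: (diacetoxyiodo)benzene PhI(OAc)2, CC(=O)OI(OC(C)=O)c1ccccc1 (supplies O3)
Why: Silanol 6 binds divalent palladium through its silicon-bound oxygen, and pivalate-assisted concerted metalation–deprotonation breaks C3–H by way of a six-membered palladacycle made up of Pd, the silanol O, Si, O2, C2 and C3. Two-electron oxidation by PhI(OAc)2 gives a tetravalent palladium aryl acetate, which collapses by C–O reductive elimination to the C3 acetate 7 and hands back divalent palladium. Catalysed by the acetic acid released, the acetyl group moves from O3 to the adjacent silanol oxygen (8), after which O3–H attacks silicon and expels acetic acid, a 5-exo-tet-type closure through pentacoordinate silicon that makes the O3–Si bond of the 1,3,2-dioxasilole ring in 9. The nearest established reaction class is the palladium-catalysed, silanol-guided ortho-hydroxylation of phenols that delivers catechols as cyclic silyl ethers, a class that also accepts electron-poor rings. No stereocentre arises. The only selectivity at stake is the choice of C–H bond, and the substrate decides it: a metal held on the O2–Si–O arm can touch just the two carbons next to C2, of which C1 is fully substituted by the ester, and the neutral ester carbonyl is too weak a ligand to pull palladium to C6.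

**Step 4**
Reactants: 9 octadecyl 2,2-di-tert-butyl-1,3,2-benzodioxasilole-4-carboxylate
Product: 10 Gentiside E (octadecyl 2,3-dihydroxybenzoate)
Conditions: Bu4NF (2.5 equiv), AcOH (3 equiv), degassed THF, 0 °C to rt, Ar; mildly acidic aqueous work-up
Reagents that add atoms: none
Why: Fluoride-mediated cleavage of the cyclic di-tert-butylsilylene ether, driven by Si–F bond strength, frees both phenols, and the acetic acid protonates each aryloxide as it forms, so neither ester cleavage by basic fluoride nor aerial oxidation of a catecholate can set in.

**Compound list**
1 | methyl salicylate (methyl 2-hydroxybenzoate) | COC(=O)c1ccccc1O | starting material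
2 | octadecan-1-ol | CCCCCCCCCCCCCCCCCCO | starting material
3 | octadecyl salicylate (octadecyl 2-hydroxybenzoate) | CCCCCCCCCCCCCCCCCCOC(=O)c1ccccc1O | intermediate
4 | di-tert-butylsilyl bis(trifluoromethanesulfonate) | CC(C)(C)[Si](OS(=O)(=O)C(F)(F)F)(OS(=O)(=O)C(F)(F)F)C(C)(C)C | starting material
5 | octadecyl 2-[di-tert-butyl(trifluoromethanesulfonyloxy)silyloxy]benzoate (not isolated) | CCCCCCCCCCCCCCCCCCOC(=O)c1ccccc1O[Si](OS(=O)(=O)C(F)(F)F)(C(C)(C)C)C(C)(C)C | intermediate
6 | octadecyl 2-[di-tert-butyl(hydroxy)silyloxy]benzoate | CCCCCCCCCCCCCCCCCCOC(=O)c1ccccc1O[Si](O)(C(C)(C)C)C(C)(C)C | intermediate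
7 | octadecyl 3-acetoxy-2-[di-tert-butyl(hydroxy)silyloxy]benzoate (not isolated) | CCCCCCCCCCCCCCCCCCOC(=O)c1cccc(OC(C)=O)c1O[Si](O)(C(C)(C)C)C(C)(C)C | intermediate
8 | octadecyl 2-[acetoxy(di-tert-butyl)silyloxy]-3-hydroxybenzoate (not isolated) | CCCCCCCCCCCCCCCCCCOC(=O)c1cccc(O)c1O[Si](OC(C)=O)(C(C)(C)C)C(C)(C)C | intermediate
9 | octadecyl 2,2-di-tert-butyl-1,3,2-benzodioxasilole-4-carboxylate | CCCCCCCCCCCCCCCCCCOC(=O)c1cccc2O[Si](C(C)(C)C)(C(C)(C)C)Oc12 | intermediate
10 | Gentiside E (octadecyl 2,3-dihydroxybenzoate; no stereocentre) | CCCCCCCCCCCCCCCCCCOC(=O)c1cccc(O)c1O | target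

Total step count: 4. Longest linear sequence: 4 steps (1 or 2 → 3 → 6 → 9 → 10).

**Steps most likely to fail**

1. **Step 3 (key step).**
   - Risk: palladation of the ester-deactivated ring may be too slow to keep pace with thermal decay of the oxidant. The ester carbonyl may chelate palladium together with the silanolate and hold the metal away from C3–H. At 100 °C in the presence of acid, the silanol may add to the neighbouring ester, or the O2–Si bond may be cleaved.
   - Fallback (oxygen brought in by way of a carbon substituent, no C–H metalation): it sets out from 3. Magnesium-mediated ortho-formylation under Casnati–Skattebøl conditions (MgCl2, Et3N, paraformaldehyde, THF, reflux) should deliver formaldehyde within the magnesium phenoxide to the one open ortho carbon, C3, and give octadecyl 3-formyl-2-hydroxybenzoate F1. Dakin oxidation with sodium percarbonate (2 Na2CO3·3 H2O2) in THF/H2O at rt under argon then turns the formyl group, by aryl migration, into octadecyl 3-(formyloxy)-2-hydroxybenzoate F2, which is hydrolysed in the same flask. After acidification the sequence comes back to the route at 10, so steps 2 to 4 are no longer needed.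

2. **Step 2.**
   - Risk: the hydrogen-bonded, ortho-flanked phenol may silylate sluggishly. The ester carbonyl may attack the strongly electrophilic Si–OTf centre beside it and start dealkylation of the ester. A second phenol may also add to silicon.
   - Fallback (silanol made by oxidation of a hydrosilane, no silyl triflate next to the ester): it sets out from 3. Silylation with the smaller di-tert-butylchlorosilane (imidazole, DMF, 40 °C) should give octadecyl 2-[(di-tert-butylsilyl)oxy]benzoate F3. Si–H bromination with N-bromosuccinimide (CH2Cl2, 0 °C; the ester-deactivated ring should resist bromination) gives octadecyl 2-[bromo(di-tert-butyl)silyloxy]benzoate F4. Hydrolysis with aqueous NaHCO3 in THF brings the sequence back to the route at 6.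

3. **Step 1.**
   - Risk: the salicylate unit may chelate titanium and slow catalyst turnover, so the equilibrium is not driven to completion and fatty alcohol remains. Isopropoxide from the catalyst may also exchange into the ester.
   - Fallback (irreversible C–O bond formation at the alkyl carbon, no acyl exchange): it sets out from 2. Mesylation (MsCl, Et3N, CH2Cl2, 0 °C) gives octadecyl methanesulfonate F5. This alkylates potassium salicylate, formed from salicylic acid and one equivalent of KHCO3, in DMF at 70 °C by SN2 displacement. With a single equivalent of weak base only the carboxylic acid is ionised, so the phenol should stay free. The sequence comes back to the route at 3.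

**Further compounds**
F1 | step 3 | octadecyl 3-formyl-2-hydroxybenzoate | CCCCCCCCCCCCCCCCCCOC(=O)c1cccc(C=O)c1O
F2 | step 3 | octadecyl 3-(formyloxy)-2-hydroxybenzoate | CCCCCCCCCCCCCCCCCCOC(=O)c1cccc(OC=O)c1O
F3 | step 2 | octadecyl 2-[(di-tert-butylsilyl)oxy]benzoate | CCCCCCCCCCCCCCCCCCOC(=O)c1ccccc1O[SiH](C(C)(C)C)C(C)(C)C
F4 | step 2 | octadecyl 2-[bromo(di-tert-butyl)silyloxy]benzoate | CCCCCCCCCCCCCCCCCCOC(=O)c1ccccc1O[Si](Br)(C(C)(C)C)C(C)(C)C
F5 | step 1 | octadecyl methanesulfonate | CCCCCCCCCCCCCCCCCCOS(C)(=O)=O
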